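The 3,4-dihydro-2H-pyran ring is disconnected at O1–C2 and C3–C4. This reveals two latent partners: crotonaldehyde (C2 with its methyl, C3, and the hydroxymethyl carbon at the aldehyde level, O1 sitting β to it) and an acyclic 2-(hydroxymethylidene)glutaconate (O1, C6, C5 with its methyl ester, C4 and the acetate arm), made by opening the lactone ring of methyl coumalate. In the key step an aminocatalytic oxa-Michael/Michael cascade joins the enol oxygen to the β-carbon of the enal and its α-carbon to the acrylate terminus, so that the ring and all three stereocentres (C2, C3, C4) arise in one operation. The step copies the enol-to-enal closure by which oleuropein aglycone forms its ring. Aldehyde reduction ends the route.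

Key step: step 4

Remark: the amino- and hydroxymethylidene C=C bonds in 2, 3, 5, 6 and 8 are configurationally mobile (push–pull or tautomeric) and are left unassigned; only the acrylate C=C is defined. Ring atoms are numbered as in the pyran: O1, C2 (CHMe), C3 (CHCH2OH), C4, C5 (C–CO2Me), C6 (=CH–O).

Step 1
Reactants: 1 methyl coumalate (methyl 2-oxo-2H-pyran-5-carboxylate)
Product: 3 (2E)-4-(methoxycarbonyl)-5-(morpholin-4-yl)penta-2,4-dienoic acid, via ring-opened (2Z)-acid 2 (not isolated)
Conditions: morpholine (1.05 equiv), CH2Cl2, 0 °C to rt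
Reagents that add atoms: morpholine, C1COCCN1
Why: Addition–elimination of the amine at C6 of the 2-pyranone (a β-acyloxyacrylate) opens the lactone to a vinylogous carbamate and a free carboxylic acid, and the push–pull diene should relax from (2Z) to (2E), which cannot relactonise; no stereocentre is formed.

Step 2
Reactants: 3 (2E)-4-(methoxycarbonyl)-5-(morpholin-4-yl)penta-2,4-dienoic acid; 4 hydroxytyrosol (4-(2-hydroxyethyl)benzene-1,2-diol)
Product: 5 1-[2-(3,4-dihydroxyphenyl)ethyl] 5-methyl (2E)-4-(morpholin-4-ylmethylidene)pent-2-enedioate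
Conditions: PPh3, DIAD, THF, 0 °C to rt
Reagents that add atoms: none
Why: Mitsunobu esterification activates only the primary alcohol of 4 and alkylates the most acidic partner, the carboxylic acid, so the catechol needs no protection and the enol stays masked as its morpholine enamine.

Step 3
Reactants: 5 1-[2-(3,4-dihydroxyphenyl)ethyl] 5-methyl (2E)-4-(morpholin-4-ylmethylidene)pent-2-enedioate
Product: 6 1-[2-(3,4-dihydroxyphenyl)ethyl] 5-methyl (2E)-4-(hydroxymethylidene)pent-2-enedioate
Conditions: 1 M aq. HCl, THF, 0 °C; cold extraction, crude enol used at once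
Reagents that add atoms: water, O
Why: Acid hydrolysis of the vinylogous carbamate (addition–elimination of water at the aminomethylidene carbon) frees the β-formyl ester enol, while the (E)-acrylate ester cannot reach the enol oxygen and should stay intact.

Step 4
Reactants: 6 1-[2-(3,4-dihydroxyphenyl)ethyl] 5-methyl (2E)-4-(hydroxymethylidene)pent-2-enedioate; 7 (E)-crotonaldehyde
Product: 9 methyl (2R,3S,4S)-4-{2-[2-(3,4-dihydroxyphenyl)ethoxy]-2-oxoethyl}-3-formyl-2-methyl-3,4-dihydro-2H-pyran-5-carboxylate (closed monoaldehyde form of oleuropein aglycone), via oxa-Michael enamine 8 (not isolated)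
Conditions: (S)-α,α-diphenylprolinol trimethylsilyl ether (20 mol %), PhCO2H (20 mol %), 7 (3 equiv), toluene, 0 °C to rt, Ar
Reagents that add atoms: none
Why: Proposed new method: the amine and 7 form the (E,E)-iminium ion, the acidic enol OH of 6 adds to its β-carbon (O1–C2), the resulting enamine 8 adds through C3 to the acrylate β-carbon C4, and hydrolysis releases 9 and the amine. The closest known reactions are the aminocatalytic oxa-Michael/Michael and sulfa-Michael/Michael annulations of enals with 2-hydroxycinnamates, 2-(2-nitrovinyl)phenols and 4-mercaptobut-2-enoates; new here is an acyclic β-formyl ester enol as the O-donor. The dihydropyran ring closes in the C3–C4 event as a 6-exo-trig enamine Michael addition, the O1–C2 event being intermolecular. C2 (R) is set by the catalyst, whose C(Ph)2OSiMe3 group shields one face of the iminium so that O1 enters at the Re face of the β-carbon; C4 should follow from a half-chair transition state with the C2 methyl and the (E)-acrylate arm pseudo-equatorial (2,4-cis), and C3, α to the aldehyde, should settle trans to both neighbours under the amine/acid conditions. The step needs O- over C-alkylation of the ambident enol: C5 is fully substituted, so C-adducts are quaternary and can revert by retro-Michael addition, whereas only the O-adduct is drained by the irreversible ring closure. Excess 7 and the acidity of 6 should keep the amine as iminium and not as a vinylogous carbamate of 6.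

Step 5
Reactants: 9 methyl (2R,3S,4S)-4-{2-[2-(3,4-dihydroxyphenyl)ethoxy]-2-oxoethyl}-3-formyl-2-methyl-3,4-dihydro-2H-pyran-5-carboxylate
Product: 10 methyl (2R,3R,4S)-4-{2-[2-(3,4-dihydroxyphenyl)ethoxy]-2-oxoethyl}-3-(hydroxymethyl)-2-methyl-3,4-dihydro-2H-pyran-5-carboxylate (target)
Conditions: NaBH4, MeOH/CH2Cl2 (1:1), −40 °C; then aq. NH4Cl
Reagents that add atoms: none
Why: Borohydride reduction of the aldehyde is much faster than attack on the two esters or the vinylogous carbonate at low temperature; no stereocentre is created and C3, already trans to both neighbours, is not disturbed (its descriptor changes from S to R only through the priority change CHO to CH2OH).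

Compound list
1 | methyl coumalate (methyl 2-oxo-2H-pyran-5-carboxylate) | COC(=O)C1=COC(=O)C=C1 | starting material
2 | (2Z)-4-(methoxycarbonyl)-5-(morpholin-4-yl)penta-2,4-dienoic acid | COC(=O)C(=CN1CCOCC1)/C=C\C(=O)O | intermediate
3 | (2E)-4-(methoxycarbonyl)-5-(morpholin-4-yl)penta-2,4-dienoic acid | COC(=O)C(=CN1CCOCC1)/C=C/C(=O)O | intermediate
4 | hydroxytyrosol (4-(2-hydroxyethyl)benzene-1,2-diol) | OCCc1ccc(O)c(O)c1 | starting material
5 | 1-[2-(3,4-dihydroxyphenyl)ethyl] 5-methyl (2E)-4-(morpholin-4-ylmethylidene)pent-2-enedioate | COC(=O)C(=CN1CCOCC1)/C=C/C(=O)OCCc1ccc(O)c(O)c1 | intermediate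
6 | 1-[2-(3,4-dihydroxyphenyl)ethyl] 5-methyl (2E)-4-(hydroxymethylidene)pent-2-enedioate | COC(=O)C(=CO)/C=C/C(=O)OCCc1ccc(O)c(O)c1 | intermediate
7 | (E)-crotonaldehyde | C/C=C/C=O | starting material
8 | 1-[2-(3,4-dihydroxyphenyl)ethyl] 5-methyl (2E)-4-({[(2R,3E)-4-{(2S)-2-[diphenyl(trimethylsilyloxy)methyl]pyrrolidin-1-yl}but-3-en-2-yl]oxy}methylidene)pent-2-enedioate | C[Si](C)(C)OC(c1ccccc1)(c1ccccc1)[C@@H]1CCCN1/C=C/[C@@H](C)OC=C(C(=O)OC)/C=C/C(=O)OCCc1ccc(O)c(O)c1 | intermediate
9 | methyl (2R,3S,4S)-4-{2-[2-(3,4-dihydroxyphenyl)ethoxy]-2-oxoethyl}-3-formyl-2-methyl-3,4-dihydro-2H-pyran-5-carboxylate | COC(=O)C1=CO[C@H](C)[C@@H](C=O)[C@@H]1CC(=O)OCCc1ccc(O)c(O)c1 | intermediate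
10 | methyl (2R,3R,4S)-4-{2-[2-(3,4-dihydroxyphenyl)ethoxy]-2-oxoethyl}-3-(hydroxymethyl)-2-methyl-3,4-dihydro-2H-pyran-5-carboxylate | COC(=O)C1=CO[C@H](C)[C@@H](CO)[C@@H]1CC(=O)OCCc1ccc(O)c(O)c1 | target

Total step count: 5. Longest linear sequence: 5 steps (from methyl coumalate 1).

Steps most likely to fail

1. Step 4 (proposed new method). Possible failures are competing C-alkylation of the enol, sequestration of the amine by condensation with the hydroxymethylidene group, poor facial selectivity in the oxa-Michael event, poor 2,4-induction in the ring closure, and Friedel–Crafts attack of the free catechol on the iminium ion. The fallback uses known chemistry and forms the same two bonds one after the other. It sets out from 6. Commercial 4,4-dimethoxybutan-2-one is reduced with a ketoreductase to (2S)-4,4-dimethoxybutan-2-ol F1. Mitsunobu O-alkylation of the acidic enol 6 with F1 (PPh3, DIAD, THF) proceeds with inversion and should give the (R)-configured enol ether acetal F2. Mild acetal hydrolysis (aq. AcOH, THF) gives the aldehyde F3. Amine-catalysed intramolecular 6-exo-trig Michael addition of F3 onto the enoate (the same prolinol silyl ether with PhCO2H, toluene) passes through enamine 8 and comes back to the route at 9.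

2. Step 3. Possible failures are incomplete hydrolysis of the push–pull enamine and loss of the hydroxytyrosyl ester by E/Z isomerisation and relactonisation to methyl coumalate during the acidic unmasking. The fallback changes the order so that hydroxytyrosol is attached only after the ring exists. It sets out from 3. Acid hydrolysis at the acid stage gives (2E)-5-hydroxy-4-(methoxycarbonyl)penta-2,4-dienoic acid F4, where relactonisation only returns methyl coumalate. The cascade of step 4 with 7 is run on F4 to give (2R,3S,4S)-elenolic acid F5. Mitsunobu esterification of F5 with 4 (PPh3, DIAD, THF) comes back to the route at 9.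

3. Step 1. Possible failures are attack of the amine at the lactone carbonyl instead of C6 (amide formation), incomplete Z-to-E equilibration, and decarboxylation of the vinylogous carbamic acid. The fallback uses hydroxide, for which both sites of attack lead to the same product. It sets out from 1. NaOH (2 equiv) in water/THF at 0 °C gives disodium (2Z)-4-(methoxycarbonyl)-5-oxidopenta-2,4-dienoate F6. Condensation of its formyl group with morpholine in AcOH-buffered solution, followed by acidification and equilibration to the (2E) acid, comes back to the route at 3.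

Further compounds
F1 | step 4 | (2S)-4,4-dimethoxybutan-2-ol | C[C@H](O)CC(OC)OC
F2 | step 4 | 1-[2-(3,4-dihydroxyphenyl)ethyl] 5-methyl (2E)-4-({[(2R)-4,4-dimethoxybutan-2-yl]oxy}methylidene)pent-2-enedioate | COC(=O)C(=CO[C@H](C)CC(OC)OC)/C=C/C(=O)OCCc1ccc(O)c(O)c1
F3 | step 4 | 1-[2-(3,4-dihydroxyphenyl)ethyl] 5-methyl (2E)-4-({[(2R)-4-oxobutan-2-yl]oxy}methylidene)pent-2-enedioate | COC(=O)C(=CO[C@H](C)CC=O)/C=C/C(=O)OCCc1ccc(O)c(O)c1
F4 | step 3 | (2E)-5-hydroxy-4-(methoxycarbonyl)penta-2,4-dienoic acid | COC(=O)C(=CO)/C=C/C(=O)O
F5 | step 3 | 2-[(2R,3S,4S)-3-formyl-5-(methoxycarbonyl)-2-methyl-3,4-dihydro-2H-pyran-4-yl]acetic acid (elenolic acid) | COC(=O)C1=CO[C@H](C)[C@@H](C=O)[C@@H]1CC(=O)O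
F6 | step 1 | disodium (2Z)-4-(methoxycarbonyl)-5-oxidopenta-2,4-dienoate | COC(=O)C(=C[O-])/C=C\C(=O)[O-].[Na+].[Na+]
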